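**Retrosynthetic overview**
1. The aryl ether C–O bond is made last, by Mitsunobu coupling of 7-hydroxy-8-methoxycoumarin (bicycle bought intact) with a (2R,3R)-epoxy alcohol; the oxirane (second ring formed) comes from Sharpless epoxidation of an (E)-allylic alcohol whose geometry is carried from geraniol.
2. The exocyclic methylene comes from a C3-phosphono lactone by Horner–Wadsworth–Emmons reaction with formaldehyde; the phosphonate is the removable activating group.
3. The lactone (first ring formed) is built by annulating the dianion of diethylphosphonoacetic acid onto a 1,2-cyclic sulfate: carbanion opening makes C3–C4, then the carboxylate closes O1–C5 with inversion.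
4. Enabling feature: lactone C4 (ring CH2) and C5 (ring CH–O) are the two carbons of a terminal 1,2-diol, so its cyclic sulfate is a 1,2-dielectrophile matched to the three-atom C3–C2(=O)–O1 dinucleophile; both diol oxygens leave as sulfate.
5. The (S)-diol comes from D-proline α-aminoxylation of the aldehyde obtained by cleaving the 6,7-alkene of O-silylated geraniol.

Key step: step 7

Assumption: 7-hydroxy-8-methoxycoumarin (daphnetin 8-methyl ether), geraniol and 2-(diethoxyphosphoryl)acetic acid are taken as purchasable.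

**Route**

Step 1
Reactants: 1 geraniol
Product: 2 tert-butyl{[(2E)-3,7-dimethylocta-2,6-dien-1-yl]oxy}diphenylsilane
Conditions: t-BuPh2SiCl, imidazole, DMF, 0 °C to rt
Reagents that add atoms: tert-butyl(chloro)diphenylsilane, CC(C)(C)[Si](Cl)(c1ccccc1)c1ccccc1
Why: Standard silylation of a primary allylic alcohol; the bulky silyl ether should survive every step up to step 9 and shield the 2,3-alkene.

Step 2
Reactants: 2 tert-butyl{[(2E)-3,7-dimethylocta-2,6-dien-1-yl]oxy}diphenylsilane
Product: 3 tert-butyl{[(2E)-5-(3,3-dimethyloxiran-2-yl)-3-methylpent-2-en-1-yl]oxy}diphenylsilane (racemic at the oxirane CH)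
Conditions: mCPBA (1.05 equiv), CH2Cl2, −20 to 0 °C
Reagents that add atoms: 3-chloroperoxybenzoic acid, OOC(=O)c1cccc(Cl)c1
Why: Prilezhaev epoxidation should take the remote 6,7-alkene first, because the 2,3-alkene is inductively deactivated by the allylic oxygen and hindered by the silyl group; the new stereocenter is destroyed in step 3.

Step 3
Reactants: 3 tert-butyl{[(2E)-5-(3,3-dimethyloxiran-2-yl)-3-methylpent-2-en-1-yl]oxy}diphenylsilane
Product: 4 (4E)-6-[(tert-butyldiphenylsilyl)oxy]-4-methylhex-4-enal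
Conditions: H5IO6, THF/Et2O, 0 °C
Reagents that add atoms: none
Why: Periodic acid opens the epoxide to the glycol and cleaves it (Malaprade-type glycol cleavage), releasing acetone and leaving the (E)-alkene and silyl ether untouched.

Step 4
Reactants: 4 (4E)-6-[(tert-butyldiphenylsilyl)oxy]-4-methylhex-4-enal
Product: 6 (2S,4E)-6-[(tert-butyldiphenylsilyl)oxy]-4-methyl-2-[(phenylamino)oxy]hex-4-en-1-ol, via α-aminoxy aldehyde 5 (not isolated)
Conditions: PhNO (slow addition), D-proline (20 mol %), DMSO, rt; then NaBH4, EtOH, 0 °C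
Reagents that add atoms: nitrosobenzene, O=Nc1ccccc1
Why: Proline-catalysed α-aminoxylation (O-selective nitroso aldol of the enamine); the carboxylic acid of D-proline hydrogen-bonds the nitroso nitrogen and delivers oxygen to one enamine face, which should set C2 as S, and immediate reduction prevents epimerization.

Step 5
Reactants: 6 (2S,4E)-6-[(tert-butyldiphenylsilyl)oxy]-4-methyl-2-[(phenylamino)oxy]hex-4-en-1-ol
Product: 7 (2S,4E)-6-[(tert-butyldiphenylsilyl)oxy]-4-methylhex-4-ene-1,2-diol
Conditions: Zn, AcOH/THF, rt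
Reagents that add atoms: none
Why: Dissolving-metal reduction cleaves the weak N–O bond without touching the stereocenter, the alkene or the silyl ether.

Step 6
Reactants: 7 (2S,4E)-6-[(tert-butyldiphenylsilyl)oxy]-4-methylhex-4-ene-1,2-diol
Product: 9 (4S)-4-[(2E)-4-[(tert-butyldiphenylsilyl)oxy]-2-methylbut-2-en-1-yl]-1,3,2-dioxathiolane 2,2-dioxide, via cyclic sulfite 8 (not isolated)
Conditions: SOCl2, Et3N, CH2Cl2, 0 °C; then RuCl3·3H2O (0.5 mol %), NaIO4 (1.1 equiv), MeCN/CH2Cl2/H2O, 0 °C, short contact
Reagents that add atoms: thionyl chloride, O=S(Cl)Cl; sodium periodate, [Na+].[O-]I(=O)(=O)=O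
Why: Two-stage cyclic sulfate formation (cyclic sulfite, then RuO4-catalysed oxidation at sulfur) leaves the carbinol configuration unchanged; low RuCl3 loading and limiting NaIO4 are chosen so that sulfur oxidation should outrun attack on the hindered trisubstituted alkene.

Step 7
Reactants: 9 (4S)-4-[(2E)-4-[(tert-butyldiphenylsilyl)oxy]-2-methylbut-2-en-1-yl]-1,3,2-dioxathiolane 2,2-dioxide; 10 2-(diethoxyphosphoryl)acetic acid
Product: 13 diethyl {(5R)-5-[(2E)-4-[(tert-butyldiphenylsilyl)oxy]-2-methylbut-2-en-1-yl]-2-oxooxolan-3-yl}phosphonate (both C3 epimers), via phosphonoacetate dianion 11 (not isolated), via sulfate monoester carboxylate 12 (not isolated)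
Conditions: 10, LiN(iPr)2 (2.0 equiv), THF, −78 to 0 °C; 9, −78 °C to rt; then DMF, 80 °C
Reagents that add atoms: none
Why: Proposed new method: the carbanion of dianion 11 should open the cyclic sulfate by SN2 attack at its unhindered primary carbon to give the dilithium sulfate monoester carboxylate 12, and on heating in DMF the carboxylate oxygen should displace the secondary sulfate at C5, forming the O1–C5 bond and expelling Li2SO4. The closest known reactions are the one-pot double displacements of 1,2-cyclic sulfates by malonate (cyclopropanes) and by amidines, the Wenker-type intramolecular displacement of sulfate monoesters, and the inversion lactonization of γ-sulfonyloxy carboxylates. The only ring closed is the five-membered lactone, by 5-exo-tet substitution at C5. C5 is set by Walden inversion of the (S) sulfate carbon, so its configuration traces back to the D-proline step (the descriptor reads R here), while C3 forms as an epimeric mixture that is erased in step 8. The step needs carbanion attack at the primary rather than the secondary sulfate carbon (secured by sterics), O- rather than C-closure in the second displacement (secured by using exactly two equivalents of base, so no carbanion remains at C3 to form a cyclopropane), and substitution rather than elimination toward the C4 hydrogens (favoured by the weakly basic carboxylate and the five-membered transition state).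

Step 8
Reactants: 13 diethyl {(5R)-5-[(2E)-4-[(tert-butyldiphenylsilyl)oxy]-2-methylbut-2-en-1-yl]-2-oxooxolan-3-yl}phosphonate
Product: 14 (5R)-5-[(2E)-4-[(tert-butyldiphenylsilyl)oxy]-2-methylbut-2-en-1-yl]-3-methylideneoxolan-2-one
Conditions: K2CO3, 37% aq. HCHO, THF, 0 °C to rt
Reagents that add atoms: formaldehyde, C=O
Why: Horner–Wadsworth–Emmons olefination of the α-phosphono lactone with formaldehyde is the standard way to an α-methylidene γ-butyrolactone and converges both C3 epimers to one product.

Step 9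
Reactants: 14 (5R)-5-[(2E)-4-[(tert-butyldiphenylsilyl)oxy]-2-methylbut-2-en-1-yl]-3-methylideneoxolan-2-one
Product: 15 (5R)-5-[(2E)-4-hydroxy-2-methylbut-2-en-1-yl]-3-methylideneoxolan-2-one
Conditions: HF·pyridine, pyridine/THF, 0 °C to rt
Reagents that add atoms: none
Why: Buffered fluoride desilylation is non-basic, so the Michael-acceptor lactone and the allylic alcohol should both survive.

Step 10
Reactants: 15 (5R)-5-[(2E)-4-hydroxy-2-methylbut-2-en-1-yl]-3-methylideneoxolan-2-one
Product: 16 (5S)-5-{[(2R,3R)-3-(hydroxymethyl)-2-methyloxiran-2-yl]methyl}-3-methylideneoxolan-2-one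
Conditions: Ti(OiPr)4 (10 mol %), D-(−)-diethyl tartrate (12 mol %), t-BuOOH (2 equiv, in isooctane), 4 Å molecular sieves, CH2Cl2, −20 °C
Reagents that add atoms: tert-butyl hydroperoxide, CC(C)(C)OO
Why: Sharpless asymmetric epoxidation acts only on the allylic-alcohol alkene (the electron-poor methylidene lactone is inert), and the D-(−)-tartrate ligand should give the (2R,3R) oxirane from the (E)-alkene regardless of the remote lactone stereocenter.

Step 11
Reactants: 16 (5S)-5-{[(2R,3R)-3-(hydroxymethyl)-2-methyloxiran-2-yl]methyl}-3-methylideneoxolan-2-one; 17 7-hydroxy-8-methoxy-2H-chromen-2-one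
Product: 18 7-{[(2R,3R)-3-methyl-3-{[(2S)-4-methylidene-5-oxooxolan-2-yl]methyl}oxiran-2-yl]methoxy}-8-methoxy-2H-chromen-2-one
Conditions: PPh3, DIAD, THF, 0 °C to rt
Reagents that add atoms: none
Why: Mitsunobu etherification alkylates the acidic coumarin phenol at the primary carbinol carbon via the alkoxyphosphonium ion; no stereocenter is involved and glycidol-type epoxy alcohols are established substrates.

**Compound list**
1 | geraniol, (2E)-3,7-dimethylocta-2,6-dien-1-ol | CC(C)=CCC/C(C)=C/CO | starting material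
2 | tert-butyl{[(2E)-3,7-dimethylocta-2,6-dien-1-yl]oxy}diphenylsilane | CC(C)=CCC/C(C)=C/CO[Si](c1ccccc1)(c1ccccc1)C(C)(C)C | intermediate
3 | tert-butyl{[(2E)-5-(3,3-dimethyloxiran-2-yl)-3-methylpent-2-en-1-yl]oxy}diphenylsilane (racemic at the oxirane CH) | CC1(C)OC1CC/C(C)=C/CO[Si](c2ccccc2)(c2ccccc2)C(C)(C)C | intermediate
4 | (4E)-6-[(tert-butyldiphenylsilyl)oxy]-4-methylhex-4-enal | O=CCC/C(C)=C/CO[Si](c1ccccc1)(c1ccccc1)C(C)(C)C | intermediate
5 | (2S,4E)-6-[(tert-butyldiphenylsilyl)oxy]-4-methyl-2-[(phenylamino)oxy]hex-4-enal | O=C[C@@H](ONc1ccccc1)C/C(C)=C/CO[Si](c1ccccc1)(c1ccccc1)C(C)(C)C | intermediate (not isolated)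
6 | (2S,4E)-6-[(tert-butyldiphenylsilyl)oxy]-4-methyl-2-[(phenylamino)oxy]hex-4-en-1-ol | OC[C@@H](ONc1ccccc1)C/C(C)=C/CO[Si](c1ccccc1)(c1ccccc1)C(C)(C)C | intermediate
7 | (2S,4E)-6-[(tert-butyldiphenylsilyl)oxy]-4-methylhex-4-ene-1,2-diol | OC[C@@H](O)C/C(C)=C/CO[Si](c1ccccc1)(c1ccccc1)C(C)(C)C | intermediate
8 | (4S)-4-[(2E)-4-[(tert-butyldiphenylsilyl)oxy]-2-methylbut-2-en-1-yl]-1,3,2-dioxathiolane 2-oxide (both configurations at sulfur) | O=S1OC[C@H](C/C(C)=C/CO[Si](c2ccccc2)(c2ccccc2)C(C)(C)C)O1 | intermediate (not isolated)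
9 | (4S)-4-[(2E)-4-[(tert-butyldiphenylsilyl)oxy]-2-methylbut-2-en-1-yl]-1,3,2-dioxathiolane 2,2-dioxide | O=S1(=O)OC[C@H](C/C(C)=C/CO[Si](c2ccccc2)(c2ccccc2)C(C)(C)C)O1 | intermediate
10 | 2-(diethoxyphosphoryl)acetic acid | CCOP(=O)(CC(=O)O)OCC | starting material
11 | dilithium 2-(diethoxyphosphoryl)acetate-2-ide (dianion of 10) | [Li+].[Li+].CCOP(=O)([CH-]C(=O)[O-])OCC | intermediate (not isolated)
12 | dilithium (4S,6E)-8-[(tert-butyldiphenylsilyl)oxy]-2-(diethoxyphosphoryl)-6-methyl-4-(sulfonatooxy)oct-6-enoate | [Li+].[Li+].CCOP(=O)(OCC)C(C[C@H](C/C(C)=C/CO[Si](c1ccccc1)(c1ccccc1)C(C)(C)C)OS(=O)(=O)[O-])C(=O)[O-] | intermediate (not isolated)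
13 | diethyl {(5R)-5-[(2E)-4-[(tert-butyldiphenylsilyl)oxy]-2-methylbut-2-en-1-yl]-2-oxooxolan-3-yl}phosphonate (both C3 epimers) | CCOP(=O)(OCC)C1C[C@@H](C/C(C)=C/CO[Si](c2ccccc2)(c2ccccc2)C(C)(C)C)OC1=O | intermediate
14 | (5R)-5-[(2E)-4-[(tert-butyldiphenylsilyl)oxy]-2-methylbut-2-en-1-yl]-3-methylideneoxolan-2-one | C=C1C[C@@H](C/C(C)=C/CO[Si](c2ccccc2)(c2ccccc2)C(C)(C)C)OC1=O | intermediate
15 | (5R)-5-[(2E)-4-hydroxy-2-methylbut-2-en-1-yl]-3-methylideneoxolan-2-one | C=C1C[C@@H](C/C(C)=C/CO)OC1=O | intermediate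
16 | (5S)-5-{[(2R,3R)-3-(hydroxymethyl)-2-methyloxiran-2-yl]methyl}-3-methylideneoxolan-2-one | C=C1C[C@@H](C[C@@]2(C)O[C@@H]2CO)OC1=O | intermediate
17 | 7-hydroxy-8-methoxy-2H-chromen-2-one | COc1c(O)ccc2ccc(=O)oc12 | starting material
18 | 7-{[(2R,3R)-3-methyl-3-{[(2S)-4-methylidene-5-oxooxolan-2-yl]methyl}oxiran-2-yl]methoxy}-8-methoxy-2H-chromen-2-one | C=C1C[C@@H](C[C@@]2(C)O[C@@H]2COc2ccc3ccc(=O)oc3c2OC)OC1=O | target

Total step count: 11. Longest linear sequence: 11 steps (1 to 18); 10 and 17 enter as purchased fragments.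

**Steps most likely to fail**

Step 7 (proposed new method). The second displacement may stall because a sulfate monoester is a poor leaving group for a carboxylate. Sulfate left unreacted would be hydrolysed on work-up, and the resulting hydroxy acid would lactonise with retention, eroding the configuration at C5. Proton transfer followed by 3-exo closure to a cyclopropane is the other leak. Fallback, from 9 back to 13, using only established displacements: 9 is opened with the sodium salt of tert-butyl 2-(diethoxyphosphoryl)acetate (NaH, THF) to give the sodium sulfate monoester F1. Its sulfate is hydrolysed with S–O cleavage (catalytic H2SO4, one equivalent of water, THF), giving the γ-hydroxy tert-butyl ester F2 with the carbinol configuration retained. Mesylation (MsCl, Et3N, CH2Cl2) gives the mesylate F3. The tert-butyl ester is cleaved under buffered conditions (Me3SiOTf, 2,6-lutidine, then aqueous work-up) to the γ-mesyloxy acid F4. Cs2CO3 in DMF then closes the same O1–C5 bond by the classical carboxylate displacement of a secondary mesylate with inversion, which returns to 13.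

Step 6. Over-oxidation may occur: RuO4 can dihydroxylate or cleave the trisubstituted alkene before oxidation at sulfur is complete. Fallback, from 4 back to 13, with no oxidant after the alkene is in place: 4 undergoes enamine-catalysed α-chlorination with 2,3,4,5,6,6-hexachlorocyclohexa-2,4-dien-1-one and (5S)-5-benzyl-2,2,3-trimethylimidazolidin-4-one trifluoroacetate. Attack anti to the benzyl group predicts that this catalyst gives the (2S)-chloride; its enantiomer would be used if a model aldehyde shows the opposite sense. This gives the (2S)-α-chloro aldehyde F5, which is reduced in the same flask (NaBH4) to the (2S)-chlorohydrin F6. Tf2O and 2,6-lutidine at −78 °C convert it into the primary triflate F7. Alkylation of dianion 11 with F7 at −78 °C gives the lithium γ-chloro carboxylate F8. On warming in DMF, F8 lactonises by carboxylate displacement of the secondary chloride with inversion and returns to 13.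

Step 11. Conjugate addition of PPh3 or of the phenoxide to the methylidene lactone, or opening of the oxirane by the phenol, may compete with O-alkylation. Fallback, from 15 to 18, which moves the ether formation ahead of the epoxidation and avoids phosphine: 15 is converted with PBr3 (Et2O, 0 °C) into the allylic bromide F9. Phenol 17 is alkylated with F9 (K2CO3, acetone) to give the allyl aryl ether F10. Shi epoxidation (D-fructose-derived ketone, KHSO5 as 2KHSO5·KHSO4·K2SO4, K2CO3 buffer, MeCN/dimethoxymethane/H2O, 0 °C) should then oxidise only the electron-rich trisubstituted alkene and arrive at 18. The ketone enantiomer is chosen by the spiro transition-state model to give the (2R,3R) oxirane.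

**Further compounds**
F1 | step 7 | sodium (4S,6E)-1-tert-butoxy-8-[(tert-butyldiphenylsilyl)oxy]-2-(diethoxyphosphoryl)-6-methyl-1-oxooct-6-en-4-yl sulfate | [Na+].CCOP(=O)(OCC)C(C[C@H](C/C(C)=C/CO[Si](c1ccccc1)(c1ccccc1)C(C)(C)C)OS(=O)(=O)[O-])C(=O)OC(C)(C)C
F2 | step 7 | tert-butyl (4S,6E)-8-[(tert-butyldiphenylsilyl)oxy]-2-(diethoxyphosphoryl)-4-hydroxy-6-methyloct-6-enoate | CCOP(=O)(OCC)C(C[C@H](C/C(C)=C/CO[Si](c1ccccc1)(c1ccccc1)C(C)(C)C)O)C(=O)OC(C)(C)C
F3 | step 7 | tert-butyl (4S,6E)-8-[(tert-butyldiphenylsilyl)oxy]-2-(diethoxyphosphoryl)-4-(methanesulfonyloxy)-6-methyloct-6-enoate | CCOP(=O)(OCC)C(C[C@H](C/C(C)=C/CO[Si](c1ccccc1)(c1ccccc1)C(C)(C)C)OS(C)(=O)=O)C(=O)OC(C)(C)C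
F4 | step 7 | (4S,6E)-8-[(tert-butyldiphenylsilyl)oxy]-2-(diethoxyphosphoryl)-4-(methanesulfonyloxy)-6-methyloct-6-enoic acid | CCOP(=O)(OCC)C(C[C@H](C/C(C)=C/CO[Si](c1ccccc1)(c1ccccc1)C(C)(C)C)OS(C)(=O)=O)C(=O)O
F5 | step 6 | (2S,4E)-6-[(tert-butyldiphenylsilyl)oxy]-2-chloro-4-methylhex-4-enal | O=C[C@@H](Cl)C/C(C)=C/CO[Si](c1ccccc1)(c1ccccc1)C(C)(C)C
F6 | step 6 | (2S,4E)-6-[(tert-butyldiphenylsilyl)oxy]-2-chloro-4-methylhex-4-en-1-ol | OC[C@@H](Cl)C/C(C)=C/CO[Si](c1ccccc1)(c1ccccc1)C(C)(C)C
F7 | step 6 | (2S,4E)-6-[(tert-butyldiphenylsilyl)oxy]-2-chloro-4-methylhex-4-en-1-yl trifluoromethanesulfonate | O=S(=O)(OC[C@@H](Cl)C/C(C)=C/CO[Si](c1ccccc1)(c1ccccc1)C(C)(C)C)C(F)(F)F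
F8 | step 6 | lithium (4S,6E)-8-[(tert-butyldiphenylsilyl)oxy]-4-chloro-2-(diethoxyphosphoryl)-6-methyloct-6-enoate | [Li+].CCOP(=O)(OCC)C(C[C@@H](Cl)C/C(C)=C/CO[Si](c1ccccc1)(c1ccccc1)C(C)(C)C)C(=O)[O-]
F9 | step 11 | (5R)-5-[(2E)-4-bromo-2-methylbut-2-en-1-yl]-3-methylideneoxolan-2-one | C=C1C[C@@H](C/C(C)=C/CBr)OC1=O
F10 | step 11 | 8-methoxy-7-{[(2E)-3-methyl-4-[(2R)-4-methylidene-5-oxooxolan-2-yl]but-2-en-1-yl]oxy}-2H-chromen-2-one | C=C1C[C@@H](C/C(C)=C/COc2ccc3ccc(=O)oc3c2OC)OC1=O
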